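Ring B of this ent-labdane is closed last by inserting a two-carbon linchpin between C5 and C8 of a ring A precursor that already carries the C9 side chain. In one operation a C5 radical, released from a hydrogen oxalate, adds to vinyltriphenylphosphonium bromide (C5–C6), the phosphonio radical is reduced to an ylide, and this olefinates the C8 methyl ketone (C7=C8). The step exploits the 1,4-relationship between the oxygenated C5 of ring A and the C8 carbonyl across the C10–C9 bond. The precursor, a 2,2,6-trimethylcyclohexyl hydrogen oxalate, stems from (S)-3-hydroxy-2,2-dimethylcyclohexanone and geranyl acetate, joined by iridium-catalysed allylation that sets C9 and C10.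

Key step: step 9

Remarks on the chemistry:
- Atom numbers C1–C20 in the text are those of the labdane skeleton.
- (S)-3-Hydroxy-2,2-dimethylcyclohexan-1-one and (S)-3-methylpentanoic acid are taken as commercial.
- From step 5 to step 9 the C5 carbinol carbon is a mixture of epimers; this centre is erased when the C5 radical forms.

Step 1
Reactants: 1 (S)-3-hydroxy-2,2-dimethylcyclohexan-1-one
Product: 2 (S)-3-(tert-butyldimethylsilyloxy)-2,2-dimethylcyclohexan-1-one
Conditions: TBSCl, imidazole, DMF, rt → 40 °C
Reagents that add atoms: tert-butyldimethylsilyl chloride, CC(C)(C)[Si](C)(C)Cl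
Why: Silyl ether formation protects the C3 hydroxyl, whose (S) configuration from the chiral pool becomes the axial C3–O bond of the target.

Step 2
Reactants: 2 (S)-3-(tert-butyldimethylsilyloxy)-2,2-dimethylcyclohexan-1-one
Product: 4 (3S)-3-(tert-butyldimethylsilyloxy)-2,2,6-trimethylcyclohexan-1-one (both C6 epimers), via lithium enolate 3 (not isolated)
Conditions: LiN(iPr)2, THF, −78 °C; then MeI, −78 → 0 °C
Reagents that add atoms: iodomethane, CI
Why: Enolate alkylation is regiospecific because only C6 (labdane C10) can be deprotonated, C2 being quaternary; the new centre forms as a mixture and becomes trigonal again in step 4.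

Step 3
Reactants: 5 geranyl acetate; 6 allyl methyl carbonate
Product: 7 (2E,6E)-8-acetoxy-6-methylocta-2,6-dien-1-yl methyl carbonate
Conditions: second-generation Grubbs catalyst (3 mol %), 6 (3 equiv), CH2Cl2, 40 °C
Reagents that add atoms: none
Why: Olefin cross-metathesis at the electron-rich isopropylidene terminus (the alkene next to the acetate is deactivated and more hindered) should give the E-allylic carbonate with release of 2-methylpropene.

Step 4
Reactants: 4 (3S)-3-(tert-butyldimethylsilyloxy)-2,2,6-trimethylcyclohexan-1-one; 7 (2E,6E)-8-acetoxy-6-methylocta-2,6-dien-1-yl methyl carbonate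
Product: 9 (3S,6S)-6-[(3R,6E)-8-acetoxy-6-methylocta-1,6-dien-3-yl]-3-(tert-butyldimethylsilyloxy)-2,2,6-trimethylcyclohexan-1-one, via barium enolate 8 (not isolated)
Conditions: Ba(OtBu)2, THF, rt; then 7, [Ir(cod)Cl]2 (2 mol %), O,O'-(1,1'-binaphthalene-2,2'-diyl) N,N-bis(1-phenylethyl)phosphoramidite (4 mol %, the enantiomer that delivers 9R), THF, 5 °C → rt
Reagents that add atoms: none
Why: Iridium-catalysed branched-selective asymmetric allylic alkylation of the fully substituted ketone enolate should form the C9–C10 bond, the chiral iridium allyl complex fixing C9 and the enolate face engaged in the ordered transition state fixing C10 (9R,10S), independent of the remote C3 centre.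

Step 5
Reactants: 9 (3S,6S)-6-[(3R,6E)-8-acetoxy-6-methylocta-1,6-dien-3-yl]-3-(tert-butyldimethylsilyloxy)-2,2,6-trimethylcyclohexan-1-one
Product: 10 (3S,6S)-3-(tert-butyldimethylsilyloxy)-6-[(3R,6E)-8-hydroxy-6-methylocta-1,6-dien-3-yl]-2,2,6-trimethylcyclohexan-1-ol (both C1 carbinol epimers)
Conditions: LiAlH4, THF, 0 °C → reflux; aqueous NaOH work-up
Reagents that add atoms: none
Why: Hydride reduction with the small LiAlH4 should reduce the doubly flanked C5 ketone and cleave the acetate in one pass; the C5 carbinol configuration is not controlled and is erased in step 9.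

Step 6
Reactants: 10 (3S,6S)-3-(tert-butyldimethylsilyloxy)-6-[(3R,6E)-8-hydroxy-6-methylocta-1,6-dien-3-yl]-2,2,6-trimethylcyclohexan-1-ol; 11 (S)-3-methylpentanoic acid
Product: 12 (2E,6R)-6-[(1S,3S)-3-(tert-butyldimethylsilyloxy)-2-hydroxy-1,3,3-trimethyl... simplified: C15 (3S)-3-methylpentanoate of diol 10
Conditions: 11 (1.1 equiv), EDC·HCl, DMAP (cat.), CH2Cl2, 0 °C
Reagents that add atoms: none
Why: Carbodiimide (Steglich-type) esterification should acylate only the primary allylic alcohol, because the C5 hydroxyl lies between two quaternary carbons; no stereocentre is touched.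

Step 7
Reactants: 12 C15 (3S)-3-methylpentanoate of diol 10
Product: 14 C5 hydrogen oxalate of 12, via chlorooxoacetate 13 (not isolated)
Conditions: (COCl)2 (3 equiv), Et2O, 0 °C → rt; then H2O, 0 °C
Reagents that add atoms: oxalyl chloride, ClC(=O)C(Cl)=O; water, O
Why: Acylation by the small, highly electrophilic oxalyl chloride should reach even the hindered C5 alcohol, and hydrolysis of the chlorooxoacetate gives the hydrogen oxalate.

Step 8
Reactants: 14 C5 hydrogen oxalate of 12
Product: 15 methyl ketone in which the vinyl group on C9 of 14 has become acetyl (9S by priority change only)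
Conditions: PdCl2 (10 mol %), CuCl, O2 (1 atm), DMF/H2O, rt
Reagents that add atoms: water, O
Why: Wacker oxidation should convert the monosubstituted vinyl group into the methyl ketone with Markovnikov regiochemistry, while the trisubstituted alkene is too hindered to coordinate palladium.

Step 9
Reactants: 15 methyl ketone hydrogen oxalate; 16 vinyltriphenylphosphonium bromide
Product: 19 (3S,5S,9R,10S,13E)-3-(tert-butyldimethylsilyloxy)labda-7,13-dien-15-yl (3S)-3-methylpentanoate, via potassium oxalate 17 (not isolated), via phosphorus ylide 18 (not isolated)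
Conditions: KOtBu (1.0 equiv), DMSO, rt; then 16 (2 equiv), Ir[dF(CF3)ppy]2(dtbbpy)PF6 (2 mol %), 4 Å MS, blue LEDs (450 nm), 40 °C, argon
Reagents that add atoms: none
Why: Proposed new method: the photoexcited iridium complex oxidises oxalate 17, which loses two CO2 to give the secondary C5 radical; this adds to C6 of 16, the α-phosphonio radical is reduced by the reduced photocatalyst to ylide 18, and C7 of 18 attacks the C8 ketone in an intramolecular Wittig olefination. The closest known reactions are the photoredox decarboxylative radical addition to vinylphosphonium salts with in situ Wittig olefination (intermolecular, three components), the Giese coupling of alkyl oxalates, and the annulation of nucleophiles with vinylphosphonium salts by conjugate addition and intramolecular Wittig reaction. Ring B closes by six-membered carbonyl olefination (6-exo attack of the ylide carbon on C8=O, then oxaphosphetane cycloreversion), so the alkene can only be C7=C8 and cis within the ring. The new C5 centre is controlled by ring A: in the chair with the C9 branch axial the α face of C5 is open and anti to that branch, while in the other chair the axial C3 silyloxy group shields the β face, so C6 should enter cis to the C10 methyl and give the trans ring fusion. The step needs this facial selectivity, addition to 16 faster than 1,5-hydrogen transfer from C12, and ring closure faster than ylide protonation; excess 16, an aprotic medium with tert-butanol as the only proton source, and the proximity of the ketone should secure them.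

Step 10
Reactants: 19 (3S,5S,9R,10S,13E)-3-(tert-butyldimethylsilyloxy)labda-7,13-dien-15-yl (3S)-3-methylpentanoate
Product: 20 (3S,5S,9R,10S,13E)-3-hydroxylabda-7,13-dien-15-yl (3S)-3-methylpentanoate
Conditions: HF (48 % aq.), MeCN, 0 °C → rt
Reagents that add atoms: none
Why: Silyl ether cleavage by HF should free the axial C3 hydroxyl without touching the esters or alkenes; C3 keeps its configuration.

Step 11
Reactants: 20 (3S,5S,9R,10S,13E)-3-hydroxylabda-7,13-dien-15-yl (3S)-3-methylpentanoate; 21 Meldrum's acid
Product: 22 (3S,5S,9R,10S,13E)-3-(carboxyacetoxy)labda-7,13-dien-15-yl (3S)-3-methylpentanoate (CNP0234792.1)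
Conditions: 21 (3 equiv), toluene, 90 °C
Reagents that add atoms: none
Why: Alcoholysis of Meldrum's acid (acylative ring opening with loss of acetone) should give the malonic half ester directly, with retention at C3.

Compound list
1 | (S)-3-hydroxy-2,2-dimethylcyclohexan-1-one | CC1(C)[C@@H](O)CCCC1=O | starting material
2 | (S)-3-(tert-butyldimethylsilyloxy)-2,2-dimethylcyclohexan-1-one | CC1(C)[C@@H](O[Si](C)(C)C(C)(C)C)CCCC1=O | intermediate
3 | lithium enolate of 2 | [Li+].CC1(C)[C@@H](O[Si](C)(C)C(C)(C)C)CCC=C1[O-] | intermediate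
4 | (3S)-3-(tert-butyldimethylsilyloxy)-2,2,6-trimethylcyclohexan-1-one (C6 epimers) | CC1CC[C@H](O[Si](C)(C)C(C)(C)C)C(C)(C)C1=O | intermediate
5 | geranyl acetate | CC(=O)OC/C=C(\C)CCC=C(C)C | starting material
6 | allyl methyl carbonate | COC(=O)OCC=C | starting material
7 | (2E,6E)-8-acetoxy-6-methylocta-2,6-dien-1-yl methyl carbonate | COC(=O)OC/C=C/CC/C(C)=C/COC(C)=O | intermediate
8 | barium enolate of 4 | [Ba+2].CC1=C([O-])C(C)(C)[C@@H](O[Si](C)(C)C(C)(C)C)CC1.CC1=C([O-])C(C)(C)[C@@H](O[Si](C)(C)C(C)(C)C)CC1 | intermediate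
9 | (3S,6S)-6-[(3R,6E)-8-acetoxy-6-methylocta-1,6-dien-3-yl]-3-(tert-butyldimethylsilyloxy)-2,2,6-trimethylcyclohexan-1-one (labdane 3S,9R,10S) | CC(=O)OC/C=C(\C)CC[C@H](C=C)[C@]1(C)CC[C@H](O[Si](C)(C)C(C)(C)C)C(C)(C)C1=O | intermediate
10 | (3S,6S)-3-(tert-butyldimethylsilyloxy)-6-[(3R,6E)-8-hydroxy-6-methylocta-1,6-dien-3-yl]-2,2,6-trimethylcyclohexan-1-ol (C1 carbinol epimers) | OC/C=C(\C)CC[C@H](C=C)[C@]1(C)CC[C@H](O[Si](C)(C)C(C)(C)C)C(C)(C)C1O | intermediate
11 | (S)-3-methylpentanoic acid | CC[C@H](C)CC(=O)O | starting material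
12 | C15 (3S)-3-methylpentanoate of diol 10 (free C5 hydroxyl) | CC[C@H](C)CC(=O)OC/C=C(\C)CC[C@H](C=C)[C@]1(C)CC[C@H](O[Si](C)(C)C(C)(C)C)C(C)(C)C1O | intermediate
13 | C5 chlorooxoacetate of 12 | CC[C@H](C)CC(=O)OC/C=C(\C)CC[C@H](C=C)[C@]1(C)CC[C@H](O[Si](C)(C)C(C)(C)C)C(C)(C)C1OC(=O)C(Cl)=O | intermediate
14 | C5 hydrogen oxalate of 12 | CC[C@H](C)CC(=O)OC/C=C(\C)CC[C@H](C=C)[C@]1(C)CC[C@H](O[Si](C)(C)C(C)(C)C)C(C)(C)C1OC(=O)C(=O)O | intermediate
15 | C8 methyl ketone, C5 hydrogen oxalate (vinyl of 14 oxidised to acetyl) | CC[C@H](C)CC(=O)OC/C=C(\C)CC[C@H](C(C)=O)[C@]1(C)CC[C@H](O[Si](C)(C)C(C)(C)C)C(C)(C)C1OC(=O)C(=O)O | intermediate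
16 | vinyltriphenylphosphonium bromide | C=C[P+](c1ccccc1)(c1ccccc1)c1ccccc1.[Br-] | starting material
17 | potassium oxalate of 15 | CC[C@H](C)CC(=O)OC/C=C(\C)CC[C@H](C(C)=O)[C@]1(C)CC[C@H](O[Si](C)(C)C(C)(C)C)C(C)(C)C1OC(=O)C(=O)[O-].[K+] | intermediate
18 | phosphorus ylide (C5 bears the 2-(triphenylphosphoranylidene)ethyl group, 5S) | CC[C@H](C)CC(=O)OC/C=C(\C)CC[C@H](C(C)=O)[C@]1(C)CC[C@H](O[Si](C)(C)C(C)(C)C)C(C)(C)[C@H]1CC=P(c1ccccc1)(c1ccccc1)c1ccccc1 | intermediate
19 | (3S,5S,9R,10S,13E)-3-(tert-butyldimethylsilyloxy)labda-7,13-dien-15-yl (3S)-3-methylpentanoate | CC[C@H](C)CC(=O)OC/C=C(\C)CC[C@@H]1C(C)=CC[C@@H]2C(C)(C)[C@@H](O[Si](C)(C)C(C)(C)C)CC[C@@]12C | intermediate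
20 | (3S,5S,9R,10S,13E)-3-hydroxylabda-7,13-dien-15-yl (3S)-3-methylpentanoate | CC[C@H](C)CC(=O)OC/C=C(\C)CC[C@@H]1C(C)=CC[C@@H]2C(C)(C)[C@@H](O)CC[C@@]12C | intermediate
21 | Meldrum's acid (2,2-dimethyl-1,3-dioxane-4,6-dione) | CC1(C)OC(=O)CC(=O)O1 | starting material
22 | (3S,5S,9R,10S,13E)-3-(carboxyacetoxy)labda-7,13-dien-15-yl (3S)-3-methylpentanoate | CC[C@H](C)CC(=O)OC/C=C(\C)CC[C@@H]1C(C)=CC[C@@H]2C(C)(C)[C@@H](OC(=O)CC(=O)O)CC[C@@]12C | target

Total step count: 11. Longest linear sequence: 10 steps (1, 2, 4–11); step 3 is a one-step branch.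

Steps most likely to fail

Step 9 (Proposed new method). The α-phosphonio radical may not be reduced to the ylide, or the ylide may be protonated before it reaches the ketone. The C5 radical may also be diverted by 1,5-hydrogen transfer from C12, and attack on the β face of C5 would give the cis-fused epimer. The fallback uses known chemistry, sets out from 15 and returns at 19, and still depends on the same C5 facial preference. The oxalate-derived C5 radical (same photocatalyst and light) is trapped by allyl phenyl sulfone through addition and β-fragmentation to give the C5-allyl methyl ketone F1, at which stage C5 epimers can be separated. Wittig methylenation of the C8 ketone with Ph3P=CH2 in THF at 0 °C gives the isopropenyl diene F2. Ring-closing metathesis with the second-generation Grubbs catalyst in CH2Cl2 at 40 °C then forms C7=C8 and gives 19.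

Step 4. With a hindered, fully substituted enolate and an aliphatic allyl carbonate, the branched-to-linear preference may erode and the enolate face may pair wrongly with the allyl face, giving the wrong relative configuration at C9/C10. The fallback sets out from 4 and returns at 9. Cross-metathesis of 5 with (Z)-but-2-ene-1,4-diol gives the allylic alcohol F3, and MsCl/Et3N converts it into the mesylate F4. O-Alkylation of the potassium enolate of 4 (KN(SiMe3)2, 18-crown-6, THF/DMPU) gives the allyl enol ether F5; the C-alkylated by-product is removed. Claisen rearrangement in toluene at 130 °C passes through the chair transition state of the (E)-allyl ether, which places H9 anti to the C10 methyl, the relative configuration of 9. Because C3 is already stereodefined, the two products are diastereomers, 9 and its (9S,10R) isomer F6, and are separated by chromatography.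

Step 11. Acylation of the axial, neopentyl C3 hydroxyl may be slow, and the malonic half ester may decarboxylate on prolonged heating. The fallback sets out from 20 and returns at 22. Esterification with 3-oxo-3-[2-(trimethylsilyl)ethoxy]propanoic acid (EDC·HCl, DMAP, CH2Cl2) gives the mixed malonate F7, and Bu4NF in THF at 0 °C releases the acid 22.

Further compounds
F1 | step 9 | C5-allyl C8 methyl ketone (5S) | CC[C@H](C)CC(=O)OC/C=C(\C)CC[C@H](C(C)=O)[C@]1(C)CC[C@H](O[Si](C)(C)C(C)(C)C)C(C)(C)[C@H]1CC=C
F2 | step 9 | C5-allyl C9-isopropenyl diene | CC[C@H](C)CC(=O)OC/C=C(\C)CC[C@H](C(C)=C)[C@]1(C)CC[C@H](O[Si](C)(C)C(C)(C)C)C(C)(C)[C@H]1CC=C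
F3 | step 4 | (2E,6E)-8-hydroxy-3-methylocta-2,6-dien-1-yl acetate | CC(=O)OC/C=C(\C)CC/C=C/CO
F4 | step 4 | (2E,6E)-8-(methanesulfonyloxy)-3-methylocta-2,6-dien-1-yl acetate | CC(=O)OC/C=C(\C)CC/C=C/COS(C)(=O)=O
F5 | step 4 | allyl enol ether of ketone 4 | CC(=O)OC/C=C(\C)CC/C=C/COC1=C(C)CC[C@H](O[Si](C)(C)C(C)(C)C)C1(C)C
F6 | step 4 | (9S,10R) diastereomer of 9 | CC(=O)OC/C=C(\C)CC[C@@H](C=C)[C@@]1(C)CC[C@H](O[Si](C)(C)C(C)(C)C)C(C)(C)C1=O
F7 | step 11 | 2-(trimethylsilyl)ethyl malonate of 20 | CC[C@H](C)CC(=O)OC/C=C(\C)CC[C@@H]1C(C)=CC[C@@H]2C(C)(C)[C@@H](OC(=O)CC(=O)OCC[Si](C)(C)C)CC[C@@]12C
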